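**Retrosynthetic overview**
- The C7=C8 (7E) olefin and the C12 acetate come last, from a one-pot acetylation/E1cB elimination of an aldol diol; the 5Z, 14Z and 17Z olefins come from one semi-hydrogenation of the triyne aldol.
- The C7–C8 bond is made by an aldol addition of a ring fragment A (C8–C20 hydroxy-cyclopentenone, used as its dianion) to a fragment B (C1–C7 ynal carrying the 4R acetate).
- Fragment A: C12 is set first, by a chiral-biphenol-catalysed (metal-free) mono-propargylboration of cyclopent-4-ene-1,3-dione; the chain is then extended by Cu-mediated coupling with 1-bromopent-2-yne.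
- Fragment B: acyl Sonogashira coupling of methyl succinyl chloride with 3,3-diethoxypropyne, asymmetric transfer hydrogenation (C4), acetylation, acetal hydrolysis.
- Ring order: the only ring (the cyclopentenone) is bought as the dione; no ring-forming step is needed.

Convention: late intermediates carry prostanoid locants (C1 = ester carbon, C8–C12 = ring). The ring carbinol is 4R in 4 and 6; the same spatial arrangement is 12S in the target, because the CIP priorities switch once C8 carries the side chain.

**Step 1**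
Reactants: 1 cyclopent-4-ene-1,3-dione; 2 allenylboronic acid pinacol ester
Product: 4 (4R)-4-hydroxy-4-(prop-2-yn-1-yl)cyclopent-2-en-1-one, via O-pinacolboryl ether 3 (not isolated)
Conditions: (S)-3,3'-Br2-BINOL (10 mol%), 2 (1.3 equiv), 4 Å MS, toluene, 0 °C → rt; then H2O work-up
Reagents that add atoms: none
Why: Proposed new method: enantioface-selective mono-propargylboration of an unprotected, C–H-acidic cyclic ene-1,3-dione, in which the chiral biphenol binds the pinacol boronate to give a more Lewis-acidic chiral boronate that transfers the allenyl group as propargyl through a closed six-membered SE2′ chair; the two carbonyls of 1 are homotopic so only the face must be chosen, the flat CH=CH flank is told from the CH2 flank as aryl is told from CH2 in cyclic aryl ketones (this sets C12), the non-basic reagent leaves alone the acidic C2–H2 that defeats Grignard additions, and the hindered mono-adduct enone does not add a second time; the closest known reaction type is the 3,3'-Br2-BINOL-catalysed allyl- and propargylboration of aryl and α,β-unsaturated ketones.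

**Step 2**
Reactants: 4 (4R)-4-hydroxy-4-(prop-2-yn-1-yl)cyclopent-2-en-1-one; 5 1-bromopent-2-yne
Product: 6 (4R)-4-hydroxy-4-(octa-2,5-diyn-1-yl)cyclopent-2-en-1-one
Conditions: CuI (20 mol%), NaI (20 mol%), K2CO3 (1.5 equiv), DMF, rt
Reagents that add atoms: none
Why: The copper acetylide formed under carbonate substitutes the propargylic bromide at its CH2Br carbon (Cu-mediated alkyne–propargyl halide coupling, the standard skipped-diyne synthesis), while the tertiary ketol and enone are untouched and C12 is not involved.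

**Step 3**
Reactants: 7 methyl 4-chloro-4-oxobutanoate; 8 3,3-diethoxyprop-1-yne
Product: 9 methyl 7,7-diethoxy-4-oxohept-5-ynoate
Conditions: PdCl2(PPh3)2 (2 mol%), CuI (4 mol%), Et3N (1.2 equiv), THF, rt
Reagents that add atoms: none
Why: Acyl Sonogashira coupling, in which the copper acetylide of 8 transmetallates to the acyl-palladium chloride formed from 7 and gives the ynone without touching the methyl ester or the acetal.

**Step 4**
Reactants: 9 methyl 7,7-diethoxy-4-oxohept-5-ynoate
Product: 10 methyl (4R)-7,7-diethoxy-4-hydroxyhept-5-ynoate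
Conditions: Ru(p-cymene)[(R,R)-TsNCH(Ph)CH(Ph)NH] (1 mol%), iPrOH, 25 °C
Reagents that add atoms: none
Why: Noyori-type asymmetric transfer hydrogenation of an alkynyl ketone, in which the alkyne takes the role of the aryl group of acetophenone so that the (R,R)-catalyst gives the 4R propargylic alcohol (this reaction class typically gives >95% ee) and leaves alkyne, ester and acetal intact.

**Step 5**
Reactants: 10 methyl (4R)-7,7-diethoxy-4-hydroxyhept-5-ynoate
Product: 11 methyl (4R)-4-acetoxy-7,7-diethoxyhept-5-ynoate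
Conditions: Ac2O, pyridine, DMAP (cat.), CH2Cl2, 0 °C (crude 10 used at once)
Reagents that add atoms: acetic anhydride, CC(=O)OC(C)=O
Why: DMAP-catalysed O-acetylation, run directly on crude 10 so that the γ-hydroxy ester has no time to lactonise; C4 is not touched.

**Step 6**
Reactants: 11 methyl (4R)-4-acetoxy-7,7-diethoxyhept-5-ynoate
Product: 12 methyl (4R)-4-acetoxy-7-oxohept-5-ynoate
Conditions: TFA–H2O (9:1), CH2Cl2, 0 °C
Reagents that add atoms: water, O
Why: Acid-catalysed acetal hydrolysis of the propargylic diethyl acetal to the ynal, under conditions short and cold enough to keep the secondary acetate and the methyl ester.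

**Step 7**
Reactants: 6 (4R)-4-hydroxy-4-(octa-2,5-diyn-1-yl)cyclopent-2-en-1-one; 12 methyl (4R)-4-acetoxy-7-oxohept-5-ynoate
Product: 14 methyl (4R)-4-acetoxy-7-hydroxy-7-[(5S)-5-hydroxy-5-(octa-2,5-diyn-1-yl)-2-oxocyclopent-3-en-1-yl]hept-5-ynoate (C7/C8 epimer mixture), via dilithium alkoxide-enolate 13 (not isolated)
Conditions: LiN(SiMe3)2 (2.1 equiv), THF, −78 °C; then 12 (1.2 equiv), −78 °C; AcOH, −78 °C
Reagents that add atoms: none
Why: Two equivalents of base give the alkoxide/α′-enolate dianion (C8 is the only enolisable position, and as a dianion it can neither lose oxide nor open by retro-aldol), which adds 1,2 to the very electrophilic ynal in a lithium aldol reaction; the new C7 and C8 centres are destroyed later so their mixture does not matter, and the mild amide base spares the skipped-diyne CH2.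

**Step 8**
Reactants: 14 methyl (4R)-4-acetoxy-7-hydroxy-7-[(5S)-5-hydroxy-5-(octa-2,5-diyn-1-yl)-2-oxocyclopent-3-en-1-yl]hept-5-ynoate
Product: 15 methyl (4R,5Z)-4-acetoxy-7-hydroxy-7-{(5S)-5-hydroxy-5-[(2Z,5Z)-octa-2,5-dien-1-yl]-2-oxocyclopent-3-en-1-yl}hept-5-enoate
Conditions: H2 (1 atm), Pd/CaCO3 poisoned with Pb(OAc)2, quinoline, EtOAc, rt, stopped after 3 equiv H2
Reagents that add atoms: none
Why: Lindlar-type cis semi-hydrogenation of three isolated alkynes (none is conjugated at this stage) sets 5Z, 14Z and 17Z by syn delivery of H2 on the poisoned Pd surface, and the quinoline-poisoned catalyst leaves the enone and the allylic C–O bonds alone.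

**Step 9**
Reactants: 15 methyl (4R,5Z)-4-acetoxy-7-hydroxy-7-{(5S)-5-hydroxy-5-[(2Z,5Z)-octa-2,5-dien-1-yl]-2-oxocyclopent-3-en-1-yl}hept-5-enoate
Product: 18 methyl (4R,5Z,7E,12S,14Z,17Z)-4,12-diacetoxy-9-oxoprosta-5,7,10,14,17-pentaen-1-oate, via C7 acetate 16 (not isolated), via 12-hydroxy dienone 17 (not isolated)
Conditions: Ac2O (6 equiv), Et3N (8 equiv), DMAP (0.5 equiv), CH2Cl2, 0 → 25 °C, dark
Reagents that add atoms: acetic anhydride, CC(=O)OC(C)=O
Why: The secondary allylic C7–OH is acetylated first and, being β to the ketone, leaves by amine-induced E1cB elimination to give the cross-conjugated dienone with the favoured 7E geometry (C6 anti to the C9 carbonyl, 5Z retained), after which DMAP-catalysed acetylation of the tertiary C12–OH completes the target; the minor 7Z isomer is removed by chromatography in the dark.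

**Compound list**
1 | cyclopent-4-ene-1,3-dione | O=C1CC(=O)C=C1 | starting material
2 | allenylboronic acid pinacol ester (4,4,5,5-tetramethyl-2-(propa-1,2-dien-1-yl)-1,3,2-dioxaborolane) | C=C=CB1OC(C)(C)C(C)(C)O1 | starting material
3 | O-pinacolboryl ether of 4 | C#CC[C@]1(OB2OC(C)(C)C(C)(C)O2)C=CC(=O)C1 | intermediate (not isolated)
4 | (4R)-4-hydroxy-4-(prop-2-yn-1-yl)cyclopent-2-en-1-one | C#CC[C@]1(O)C=CC(=O)C1 | intermediate
5 | 1-bromopent-2-yne | CCC#CCBr | starting material
6 | (4R)-4-hydroxy-4-(octa-2,5-diyn-1-yl)cyclopent-2-en-1-one | CCC#CCC#CC[C@]1(O)C=CC(=O)C1 | intermediate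
7 | methyl 4-chloro-4-oxobutanoate | COC(=O)CCC(Cl)=O | starting material
8 | 3,3-diethoxyprop-1-yne | C#CC(OCC)OCC | starting material
9 | methyl 7,7-diethoxy-4-oxohept-5-ynoate | CCOC(OCC)C#CC(=O)CCC(=O)OC | intermediate
10 | methyl (4R)-7,7-diethoxy-4-hydroxyhept-5-ynoate | CCOC(OCC)C#C[C@@H](CCC(=O)OC)O | intermediate
11 | methyl (4R)-4-acetoxy-7,7-diethoxyhept-5-ynoate | CCOC(OCC)C#C[C@@H](CCC(=O)OC)OC(C)=O | intermediate
12 | methyl (4R)-4-acetoxy-7-oxohept-5-ynoate | O=CC#C[C@@H](CCC(=O)OC)OC(C)=O | intermediate
13 | dilithium alkoxide-enolate of 6 | CCC#CCC#CC[C@]1([O-])C=CC([O-])=C1.[Li+].[Li+] | intermediate (not isolated)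
14 | methyl (4R)-4-acetoxy-7-hydroxy-7-[(5S)-5-hydroxy-5-(octa-2,5-diyn-1-yl)-2-oxocyclopent-3-en-1-yl]hept-5-ynoate (C7/C8 epimer mixture) | CCC#CCC#CC[C@]1(O)C=CC(=O)C1C(O)C#C[C@@H](CCC(=O)OC)OC(C)=O | intermediate
15 | methyl (4R,5Z)-4-acetoxy-7-hydroxy-7-{(5S)-5-hydroxy-5-[(2Z,5Z)-octa-2,5-dien-1-yl]-2-oxocyclopent-3-en-1-yl}hept-5-enoate (C7/C8 epimer mixture) | CC/C=C\C/C=C\C[C@]1(O)C=CC(=O)C1C(O)/C=C\[C@@H](CCC(=O)OC)OC(C)=O | intermediate
16 | C7 acetate of 15 | CC/C=C\C/C=C\C[C@]1(O)C=CC(=O)C1C(OC(C)=O)/C=C\[C@@H](CCC(=O)OC)OC(C)=O | intermediate (not isolated)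
17 | methyl (4R,5Z,7E,12S,14Z,17Z)-4-acetoxy-12-hydroxy-9-oxoprosta-5,7,10,14,17-pentaen-1-oate | CC/C=C\C/C=C\C[C@]1(O)C=CC(=O)/C1=C/C=C\[C@@H](CCC(=O)OC)OC(C)=O | intermediate (not isolated)
18 | methyl (4R,5Z,7E,12S,14Z,17Z)-4,12-diacetoxy-9-oxoprosta-5,7,10,14,17-pentaen-1-oate (17,18-dehydro-clavulone I) | CC/C=C\C/C=C\C[C@]1(OC(C)=O)C=CC(=O)/C1=C/C=C\[C@@H](CCC(=O)OC)OC(C)=O | target

**Step count**
Total: 9 steps. Longest linear sequence: 7 steps (steps 3 to 9); the ring fragment takes 2 steps (steps 1 and 2).

**Three steps most likely to fail**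

Step 1 (the proposed new propargylboration). The free dione may be consumed through its acidic CH2 or react as a Michael acceptor, and the ee and the sense of induction are untested for this substrate class. The catalyst enantiomer is therefore fixed only after a Mosher analysis of 4; both antipodes are available. The fallback sets out from 1 and comes back at 4. Compound 1 is mono-ketalised with 2,2-dimethylpropane-1,3-diol (TsOH, benzene, Dean–Stark) to 8,8-dimethyl-6,10-dioxaspiro[4.5]dec-3-en-2-one F1. This ordinary conjugated ketone is propargylated with 2 under the documented biphenol protocol for ketones ((S)-3,3'-Br2-BINOL 10 mol%, neat, gentle heating), through the O-pinacolboryl ether F2, to (2R)-8,8-dimethyl-2-(prop-2-yn-1-yl)-6,10-dioxaspiro[4.5]dec-3-en-2-ol F3. PPTS in wet acetone then unmasks the ketone and gives 4.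

Step 8 (three semi-hydrogenations at once on a polyfunctional aldol). Over-reduction of the skipped diene, slow reduction of the ring enone, or incomplete conversion would give inseparable mixtures. The fallback sets out from 6 and comes back at 15, and spreads the reductions over simpler substrates. Compound 6 alone is semi-hydrogenated (Pd/CaCO3 poisoned with Pb(OAc)2, quinoline, 2 equiv H2; a plain fatty-acid-type skipped diyne) to (4R)-4-hydroxy-4-[(2Z,5Z)-octa-2,5-dien-1-yl]cyclopent-2-en-1-one F4. LiN(SiMe3)2 (2.1 equiv, THF, −78 °C) converts it into the ketol dianion F5, which adds to 12 to give the mono-alkyne aldol methyl (4R)-4-acetoxy-7-hydroxy-7-{(5S)-5-hydroxy-5-[(2Z,5Z)-octa-2,5-dien-1-yl]-2-oxocyclopent-3-en-1-yl}hept-5-ynoate F6. One semi-hydrogenation of this single alkyne (1 equiv H2, same catalyst) then gives 15.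

Step 9 (acetylation, elimination and tertiary acetylation in one flask). The elimination of acetate may stall, the 7E/7Z ratio may be poor, or the tertiary hydroxyl may resist DMAP catalysis. The fallback sets out from 15, comes back at 17 (now isolated) and from there reaches 18; it separates dehydration from acylation and uses a different leaving group and a different mode of acylation. MsCl (1.1 equiv), Et3N, CH2Cl2, −40 → 0 °C converts the secondary allylic hydroxyl into the C7 methanesulfonate F7, which eliminates by E1cB in the flask to give 17. Compound 17 is purified to the 7E isomer and then acetylated under Lewis-acid catalysis (Ac2O, Sc(OTf)3 cat., MeCN, −20 °C) to 18; ionisation at C12 is not a concern because the cation would be an antiaromatic oxo-cyclopentadienyl cation.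

**Further compounds**
F1 | step 1 | 8,8-dimethyl-6,10-dioxaspiro[4.5]dec-3-en-2-one | O=C1CC2(OCC(C)(C)CO2)C=C1
F2 | step 1 | O-pinacolboryl ether of F3 | C#CC[C@]1(OB3OC(C)(C)C(C)(C)O3)C=CC2(OCC(C)(C)CO2)C1
F3 | step 1 | (2R)-8,8-dimethyl-2-(prop-2-yn-1-yl)-6,10-dioxaspiro[4.5]dec-3-en-2-ol | C#CC[C@]1(O)C=CC2(OCC(C)(C)CO2)C1
F4 | step 8 | (4R)-4-hydroxy-4-[(2Z,5Z)-octa-2,5-dien-1-yl]cyclopent-2-en-1-one | CC/C=C\C/C=C\C[C@]1(O)C=CC(=O)C1
F5 | step 8 | ketol dianion (dilithium alkoxide-enolate of F4) | CC/C=C\C/C=C\C[C@]1([O-])C=CC([O-])=C1.[Li+].[Li+]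
F6 | step 8 | methyl (4R)-4-acetoxy-7-hydroxy-7-{(5S)-5-hydroxy-5-[(2Z,5Z)-octa-2,5-dien-1-yl]-2-oxocyclopent-3-en-1-yl}hept-5-ynoate | CC/C=C\C/C=C\C[C@]1(O)C=CC(=O)C1C(O)C#C[C@@H](CCC(=O)OC)OC(C)=O
F7 | step 9 | C7 methanesulfonate of 15 | CC/C=C\C/C=C\C[C@]1(O)C=CC(=O)C1C(OS(C)(=O)=O)/C=C\[C@@H](CCC(=O)OC)OC(C)=O
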